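1. The amounts come first: c(precatalyst) = 0.22 mM stands far below c(substrate) = 0.050 M, so each catalyst has to go round many times, and the flask can be reckoned by counting rounds. Each round takes up one substrate and gives one product and one released group.

| flask | substrate | partner | scavenger | precatalyst | remark | time |
|---|---|---|---|---|---|---|
| ochre | 0.050 M | 0.035 M | 0.018 M | 0.22 mM | run made earlier |  |
| amber | 0.050 M | 0.035 M | 0.031 M | 0.22 mM | run made earlier |  |
| Wednesday's | 0.050 M | 0.0350 M | 0.0150 M | 0.22 mM |  | 10 min |
| Sunday's | 0.050 M | 0.0350 M | 0.0220 M | 0.22 mM |  | 10 min |

- ochre (time / min: substrate / %, product / %): 0.417: 96, 0; 1.33: 99, 4; 2.50: 91, 3; 4.00: 90, 7; 5.00: 85, 12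
- amber (time / min: substrate / %, product / %): 0.417: 99, 0; 1.33: 99, 2; 2.50: 95, 2; 4.00: 90, 10; 5.00: 89, 9

(scatter of a reading: 1.5 percentage points)

1. part of the substrate that has reacted at the end, Wednesday's
2. part of the substrate that has reacted at the end, Sunday's
3. what raising the concentration of scavenger from its lowest to its highest value here does to the part of the substrate that has reacted (changes below 5 percentage points count as none) (it rises / no change / it falls)

- amounts and yields of released group count idle adduct too
- steps thought possible: substrate + released group <-> idle adduct; scavenger + released group -> scavenged by-product; catalyst intermediate B <-> released group + catalyst intermediate C; partner + catalyst intermediate A <-> catalyst intermediate B; partner + precatalyst -> free catalyst + spent reagent; substrate + free catalyst -> catalyst intermediate A; catalyst intermediate C <-> free catalyst + product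
- what has gone from substrate into another species counts as reacted, even if it can come back

2. Scavenger: from ochre (0.018 M) to amber (0.031 M), the last product readings go from 12% to 9%. That gap of 3 percentage points is set against a scatter of 1.5 points per reading, so a rough value of c(scavenger) serves, provided it keeps up with the released group.

3. Substrate, partner, precatalyst: Wednesday's and Sunday's carry the charges of both runs, so errors in their effects do not enter this reckoning.

4. Time matters: the runs must be carried a further 5.00 min. The number needed is therefore the turnover frequency, the rounds per minute per catalyst charged. Taking the mean product of the two runs, it is 2.27 /min up to 2.50 min, then 7.27 /min up to 5.00 min. Scatter in this later rate shifts the end by 3 points.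

5. The mean substrate lost by 5.00 min, 13.0%, is 29.5 rounds. Holding the later frequency adds up to 65.9 rounds, so this reckoning gives 29.0% for both flasks. In this estimate that counts as 14.5 mM of released group, less than Wednesday's 0.0150 M of scavenger, so no trend is expected.

6. The forecast gave 23.5% (17% to 31%) for Wednesday's and 23% (17% to 30%) for Sunday's, with trend "no change", “allowing slight slowing as substrate and partner deplete”. The reckoning here stands higher.

7. The flasks give 33.1% for Wednesday's and 31.7% for Sunday's, with trend "no change" (−1.4 points).

    substrate + released group ⇌ idle adduct, settled at all times (K = 31.0 /M)
    scavenger + released group → scavenged by-product (k = 1.80 /M/s)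
    catalyst intermediate B ⇌ released group + catalyst intermediate C (K = 0.0480 M, k = 7.80 /s)
    partner + catalyst intermediate A ⇌ catalyst intermediate B (K = 14.0 /M, k = 18.0 /M/s)
    partner + precatalyst → free catalyst + spent reagent (k = 0.0610 /M/s)
    substrate + free catalyst → catalyst intermediate A (k = 58.0 /M/s)
    catalyst intermediate C ⇌ free catalyst + product (K = 0.0100 M, k = 2.10 /s)

8. Wednesday's turnover frequency rose from 4.89 /min in its first half to 8.00 /min in its second, while precatalyst fell from 54.7% to 34.6% of the catalyst charged. The wait for active catalyst, together with the short time allowed, is part of what holds the flask at 33.1%: without the wait it reaches 56.4%, and at tenfold time 79.4%. A neighbour flask, Sunday's with 0.021 M of partner, averaged 3.42 /min against Sunday's 6.50 /min, and ended at 16.7% reacted.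

Readings and results are simulated with constants of no real substance, noise included.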